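The route rests on cutting the diaryl ether between the oxygen on the para-phenylene ring B and C2 of ring A. On ring A this ether carbon is ortho to the phenol carbon C1, so C1 can first carry a formyl group that activates an ortho C–F bond for SNAr and is afterwards oxidised to the C1 hydroxyl. In one operation the ring B phenoxide displaces fluoride, forming the O–C2 bond and the 18-membered ring. The precursor is an open-chain 2-fluorobenzaldehyde (ring A) tied by an ethano bridge to ring D, whose ether oxygen holds an O-methylated ring C bearing the 2-(4-hydroxyphenyl)ethyl arm (ring B).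

Key step: step 8

Ring labels: ring A is the 1,2,4-trisubstituted ring with the OH ortho to the ether to ring B; ring B is the para-phenylene ring; ring C is the 1,2,3-trisubstituted ring with the second OH; ring D is the meta-phenylene ring.

Assumption: marchantin C has no stereocentre and no configurationally stable axis or plane, so the target is one achiral compound and no step has to control configuration.

Step 1
Reactants: 1 4-bromo-2-fluorobenzaldehyde
Product: 2 2-(4-bromo-2-fluorophenyl)-1,3-dioxolane
Conditions: ethylene glycol, TsOH·H2O (cat.), toluene, reflux, Dean–Stark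
Reagents that add atoms: ethylene glycol, OCCO
Why: Acid-catalysed acetalisation with azeotropic removal of water masks the aldehyde, which switches off the activation of the ortho fluoride for step 3 and protects the carbonyl from the hydrogenation of step 6.

Step 2
Reactants: 2 2-(4-bromo-2-fluorophenyl)-1,3-dioxolane; 3 3-ethynylphenol
Product: 4 3-{[4-(1,3-dioxolan-2-yl)-3-fluorophenyl]ethynyl}phenol
Conditions: PdCl2(PPh3)2 (cat.), CuI (cat.), Et3N, THF, 60 °C, degassed
Reagents that add atoms: none
Why: Sonogashira coupling of an aryl bromide with a terminal arylalkyne tolerates the free phenol and the acetal, leaves the C–F bond untouched and installs both carbons of the ring A–ring D bridge.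

Step 3
Reactants: 4 3-{[4-(1,3-dioxolan-2-yl)-3-fluorophenyl]ethynyl}phenol; 5 2-fluoro-3-methoxybenzaldehyde
Product: 6 2-(3-{[4-(1,3-dioxolan-2-yl)-3-fluorophenyl]ethynyl}phenoxy)-3-methoxybenzaldehyde
Conditions: K2CO3, DMF, 100 °C
Reagents that add atoms: none
Why: Intermolecular SNAr in which the ring D phenoxide displaces the fluoride of 5, activated by its ortho formyl group, while the ring A fluoride next to an acetal is not activated and should stay in place.

Step 4
Reactants: 7 4-(benzyloxy)benzyl chloride
Product: 8 [4-(benzyloxy)benzyl]triphenylphosphonium chloride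
Conditions: PPh3, toluene, reflux
Reagents that add atoms: triphenylphosphine, c1ccc(cc1)P(c1ccccc1)c1ccccc1
Why: SN2 quaternisation of a benzylic chloride by triphenylphosphine should give the crystalline Wittig salt.

Step 5
Reactants: 6 2-(3-{[4-(1,3-dioxolan-2-yl)-3-fluorophenyl]ethynyl}phenoxy)-3-methoxybenzaldehyde; 8 [4-(benzyloxy)benzyl]triphenylphosphonium chloride
Product: 10 2-{4-[(3-{2-[2-(4-benzyloxyphenyl)ethenyl]-6-methoxyphenoxy}phenyl)ethynyl]-2-fluorophenyl}-1,3-dioxolane (mixture of E and Z alkene isomers), via benzylidenephosphorane 9 (not isolated)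
Conditions: 8, KOtBu, THF, 0 °C; then 6, 0 °C to rt
Reagents that add atoms: none
Why: Wittig olefination with a semi-stabilised benzylic ylide joins ring B to the ring C aldehyde; the alkene geometry is irrelevant because step 6 saturates the double bond.

Step 6
Reactants: 10 stilbene alkyne acetal (E/Z mixture)
Product: 11 4-{2-[2-(3-{2-[4-(1,3-dioxolan-2-yl)-3-fluorophenyl]ethyl}phenoxy)-3-methoxyphenyl]ethyl}phenol
Conditions: H2 (1 atm), 10% Pd/C, NaHCO3 (trace), EtOAc/EtOH, rt
Reagents that add atoms: none
Why: Catalytic hydrogenation saturates the alkyne and the stilbene and hydrogenolyses the phenolic benzyl ether, which should be cleaved far faster than the electron-poor cyclic acetal under neutral conditions, while the aryl fluoride and the methyl and diaryl ethers are inert.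

Step 7
Reactants: 11 saturated phenol acetal
Product: 12 2-fluoro-4-[2-(3-{2-[2-(4-hydroxyphenyl)ethyl]-6-methoxyphenoxy}phenyl)ethyl]benzaldehyde
Conditions: 1 M HCl, THF, rt
Reagents that add atoms: water, O
Why: Acid-catalysed acetal hydrolysis releases the aldehyde, and the free phenol and the now activated aryl fluoride coexist because SNAr needs the phenoxide, which is absent in acid.

Step 8
Reactants: 12 2-fluoro-4-[2-(3-{2-[2-(4-hydroxyphenyl)ethyl]-6-methoxyphenoxy}phenyl)ethyl]benzaldehyde
Product: 13 macrocyclic 2-aryloxybenzaldehyde (marchantin C skeleton with CHO in place of the ring A hydroxyl and OMe on ring C)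
Conditions: Cs2CO3, 4 Å MS, DMSO, 100 °C, Ar, syringe-pump addition of 12 (final 0.003 M)
Reagents that add atoms: none
Why: Caesium carbonate deprotonates the ring B phenol and the phenoxide adds to C2 of ring A, the fluorine-bearing carbon ortho to the formyl group, giving a Meisenheimer-type anion whose charge is delocalised onto the aldehyde oxygen; loss of fluoride then completes the addition–elimination and forms the O–C2 bond. The closest known reaction type is the SNAr macrocyclisation of phenoxides onto fluoroarenes activated by an ortho nitro or carbonyl group. The 18-membered ring closes in a formally exo mode, the C–F bond lying outside the ring that forms, and the two flexible ethano bridges let the chain ends meet without severe strain. No stereocentre is created. Chemoselectivity is built into 12: ring B carries the only free phenol, because the ring C oxygen is kept as its methyl ether, and the only activated C–F bond is the one ortho to the aldehyde. The remaining requirement, ring closure ahead of oligomerisation, is met by slow addition, which keeps the phenoxide highly dilute.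

Step 9
Reactants: 13 macrocyclic 2-aryloxybenzaldehyde
Product: 15 ring C O-methyl ether of marchantin C (ring A phenol free), via aryl formate 14 (not isolated)
Conditions: mCPBA, CH2Cl2, 0 °C to rt; then K2CO3 (cat.), MeOH, rt
Reagents that add atoms: mCPBA, O=C(OO)c1cccc(Cl)c1
Why: Baeyer–Villiger (Dakin-type) oxidation, in which the electron-rich ring A aryl group, bearing an ortho aryloxy and a para alkyl donor, should migrate to oxygen in the Criegee intermediate to give formate 14, whose mild methanolysis frees the phenol exactly ortho to the new ether.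

Step 10
Reactants: 15 ring C O-methyl ether of marchantin C
Product: 16 marchantin C
Conditions: BBr3, CH2Cl2, −78 °C to rt; then H2O
Reagents that add atoms: none
Why: Boron tribromide demethylation of the aryl methyl ether (Lewis acid complexation, then bromide attack on the methyl group) should leave both diaryl ethers intact and give the ring C phenol after hydrolysis.

Compound list
1 | 4-bromo-2-fluorobenzaldehyde | O=Cc1ccc(Br)cc1F | starting material
2 | 2-(4-bromo-2-fluorophenyl)-1,3-dioxolane | Fc1cc(Br)ccc1C1OCCO1 | intermediate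
3 | 3-ethynylphenol | C#Cc1cccc(O)c1 | starting material
4 | 3-{[4-(1,3-dioxolan-2-yl)-3-fluorophenyl]ethynyl}phenol | Oc1cccc(c1)C#Cc1ccc(C2OCCO2)c(F)c1 | intermediate
5 | 2-fluoro-3-methoxybenzaldehyde | COc1cccc(C=O)c1F | starting material
6 | 2-(3-{[4-(1,3-dioxolan-2-yl)-3-fluorophenyl]ethynyl}phenoxy)-3-methoxybenzaldehyde | COc1cccc(C=O)c1Oc1cccc(c1)C#Cc1ccc(C2OCCO2)c(F)c1 | intermediate
7 | 4-(benzyloxy)benzyl chloride | ClCc1ccc(OCc2ccccc2)cc1 | starting material
8 | [4-(benzyloxy)benzyl]triphenylphosphonium chloride | [Cl-].c1ccc(cc1)[P+](Cc1ccc(OCc2ccccc2)cc1)(c1ccccc1)c1ccccc1 | intermediate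
9 | [4-(benzyloxy)benzylidene]triphenylphosphorane | c1ccc(cc1)P(=Cc1ccc(OCc2ccccc2)cc1)(c1ccccc1)c1ccccc1 | intermediate (not isolated)
10 | 2-{4-[(3-{2-[2-(4-benzyloxyphenyl)ethenyl]-6-methoxyphenoxy}phenyl)ethynyl]-2-fluorophenyl}-1,3-dioxolane, E/Z mixture | COc1cccc(C=Cc2ccc(OCc3ccccc3)cc2)c1Oc1cccc(c1)C#Cc1ccc(C2OCCO2)c(F)c1 | intermediate
11 | 4-{2-[2-(3-{2-[4-(1,3-dioxolan-2-yl)-3-fluorophenyl]ethyl}phenoxy)-3-methoxyphenyl]ethyl}phenol | COc1cccc(CCc2ccc(O)cc2)c1Oc1cccc(c1)CCc1ccc(C2OCCO2)c(F)c1 | intermediate
12 | 2-fluoro-4-[2-(3-{2-[2-(4-hydroxyphenyl)ethyl]-6-methoxyphenoxy}phenyl)ethyl]benzaldehyde | O=Cc1ccc(CCc2cccc(Oc3c(CCc4ccc(O)cc4)cccc3OC)c2)cc1F | intermediate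
13 | macrocyclic 2-aryloxybenzaldehyde (CHO on ring A, OMe on ring C) | O=Cc1ccc2cc1Oc1ccc(cc1)CCc1cccc(OC)c1Oc1cccc(c1)CC2 | intermediate
14 | macrocyclic aryl formate (OCHO on ring A, OMe on ring C) | O=COc1ccc2cc1Oc1ccc(cc1)CCc1cccc(OC)c1Oc1cccc(c1)CC2 | intermediate (not isolated)
15 | ring C O-methyl ether of marchantin C | Oc1ccc2cc1Oc1ccc(cc1)CCc1cccc(OC)c1Oc1cccc(c1)CC2 | intermediate
16 | marchantin C | Oc1ccc2cc1Oc1ccc(cc1)CCc1cccc(O)c1Oc1cccc(c1)CC2 | target

Total step count: 10. Longest linear sequence: 9 steps (steps 1, 2, 3, 5, 6, 7, 8, 9, 10); step 4 is a one-step side branch.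

Steps most likely to fail

Step 8. Intermolecular SNAr may outrun ring closure and give oligomers, or the single formyl group may activate the fluoride too weakly at the dilution needed. The fallback makes the same O–C2(ring A) bond first, intermolecularly, and closes the ring instead at the ring B–ring C bridge by an intramolecular Horner–Wadsworth–Emmons olefination, a closure known for this ring system. It sets out from 1 and comes back at 13.
- SNAr of 1 with diethyl (4-hydroxybenzyl)phosphonate (K2CO3, DMF, 80 °C) should give diethyl [4-(5-bromo-2-formylphenoxy)benzyl]phosphonate F1.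
- Acetalisation as in step 1 gives diethyl {4-[5-bromo-2-(1,3-dioxolan-2-yl)phenoxy]benzyl}phosphonate F2.
- Sonogashira coupling with 3 gives diethyl (4-{2-(1,3-dioxolan-2-yl)-5-[(3-hydroxyphenyl)ethynyl]phenoxy}benzyl)phosphonate F3.
- Hydrogenation of the alkyne (H2, Pd/C, EtOAc) gives diethyl (4-{2-(1,3-dioxolan-2-yl)-5-[2-(3-hydroxyphenyl)ethyl]phenoxy}benzyl)phosphonate F4.
- SNAr with 5 as in step 3 gives diethyl [4-(2-(1,3-dioxolan-2-yl)-5-{2-[3-(2-formyl-6-methoxyphenoxy)phenyl]ethyl}phenoxy)benzyl]phosphonate F5.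
- KOtBu in THF under high dilution closes the 18-membered ring to the macrocyclic (E)-stilbene dioxolane F6.
- Hydrogenation gives the saturated macrocyclic dioxolane F7, and 1 M HCl in THF then gives 13.

Step 9. Hydride may migrate instead of the aryl group in the Criegee intermediate, so that the aldehyde is oxidised to the carboxylic acid, or the oxidation may be slow. The fallback turns the aldehyde into a methyl ketone, where only the aryl group is a competent migrating group. It sets out from 13 and comes back at 15.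
- MeMgBr (THF, 0 °C) gives the racemic macrocyclic 1-arylethanol F8.
- Dess–Martin periodinane gives the macrocyclic aryl methyl ketone F9.
- mCPBA (CH2Cl2, cat. TFA) gives the macrocyclic aryl acetate F10 by Baeyer–Villiger oxidation with aryl migration.
- K2CO3 in MeOH then gives 15.

Step 6. The benzylic C–O bonds of the dioxolane may be hydrogenolysed, or the acetal may be hydrolysed by catalyst acidity and the aldehyde reduced, while the benzyl ether is being removed. The fallback builds the ring B–ring C bridge without any protecting group on the ring B phenol, so that only C≡C bonds need hydrogen. It sets out from 6 and comes back at 11.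
- Ohira–Bestmann homologation of 6 (dimethyl (1-diazo-2-oxopropyl)phosphonate, K2CO3, MeOH, rt) gives the terminal alkyne 2-(4-{[3-(2-ethynyl-6-methoxyphenoxy)phenyl]ethynyl}-2-fluorophenyl)-1,3-dioxolane F11.
- Sonogashira coupling with 4-iodophenol (PdCl2(PPh3)2, CuI, Et3N, THF, rt) gives the bis-alkyne 4-{[2-(3-{[4-(1,3-dioxolan-2-yl)-3-fluorophenyl]ethynyl}phenoxy)-3-methoxyphenyl]ethynyl}phenol F12.
- Brief hydrogenation (H2, Pd/C, EtOAc with a little Et3N, rt) saturates both alkynes and gives 11.

Further compounds
F1 | step 8 | diethyl [4-(5-bromo-2-formylphenoxy)benzyl]phosphonate | CCOP(=O)(Cc1ccc(Oc2cc(Br)ccc2C=O)cc1)OCC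
F2 | step 8 | diethyl {4-[5-bromo-2-(1,3-dioxolan-2-yl)phenoxy]benzyl}phosphonate | CCOP(=O)(Cc1ccc(Oc2cc(Br)ccc2C2OCCO2)cc1)OCC
F3 | step 8 | diethyl (4-{2-(1,3-dioxolan-2-yl)-5-[(3-hydroxyphenyl)ethynyl]phenoxy}benzyl)phosphonate | CCOP(=O)(Cc1ccc(Oc2cc(C#Cc3cccc(O)c3)ccc2C2OCCO2)cc1)OCC
F4 | step 8 | diethyl (4-{2-(1,3-dioxolan-2-yl)-5-[2-(3-hydroxyphenyl)ethyl]phenoxy}benzyl)phosphonate | CCOP(=O)(Cc1ccc(Oc2cc(CCc3cccc(O)c3)ccc2C2OCCO2)cc1)OCC
F5 | step 8 | diethyl [4-(2-(1,3-dioxolan-2-yl)-5-{2-[3-(2-formyl-6-methoxyphenoxy)phenyl]ethyl}phenoxy)benzyl]phosphonate | CCOP(=O)(Cc1ccc(Oc2cc(CCc3cccc(Oc4c(C=O)cccc4OC)c3)ccc2C2OCCO2)cc1)OCC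
F6 | step 8 | macrocyclic (E)-stilbene dioxolane (13 with an E CH=CH bridge between rings B and C and the CHO as 1,3-dioxolane) | C1COC(O1)c1ccc2cc1Oc1ccc(cc1)/C=C/c1cccc(OC)c1Oc1cccc(c1)CC2
F7 | step 8 | saturated macrocyclic dioxolane (1,3-dioxolane acetal of 13) | C1COC(O1)c1ccc2cc1Oc1ccc(cc1)CCc1cccc(OC)c1Oc1cccc(c1)CC2
F8 | step 9 | racemic macrocyclic 1-arylethanol (13 with CH(OH)CH3 in place of CHO) | CC(O)c1ccc2cc1Oc1ccc(cc1)CCc1cccc(OC)c1Oc1cccc(c1)CC2
F9 | step 9 | macrocyclic aryl methyl ketone (13 with COCH3 in place of CHO) | CC(=O)c1ccc2cc1Oc1ccc(cc1)CCc1cccc(OC)c1Oc1cccc(c1)CC2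
F10 | step 9 | macrocyclic aryl acetate (O-acetate of 15) | CC(=O)Oc1ccc2cc1Oc1ccc(cc1)CCc1cccc(OC)c1Oc1cccc(c1)CC2
F11 | step 6 | 2-(4-{[3-(2-ethynyl-6-methoxyphenoxy)phenyl]ethynyl}-2-fluorophenyl)-1,3-dioxolane | COc1cccc(C#C)c1Oc1cccc(c1)C#Cc1ccc(C2OCCO2)c(F)c1
F12 | step 6 | 4-{[2-(3-{[4-(1,3-dioxolan-2-yl)-3-fluorophenyl]ethynyl}phenoxy)-3-methoxyphenyl]ethynyl}phenol | COc1cccc(C#Cc2ccc(O)cc2)c1Oc1cccc(c1)C#Cc1ccc(C2OCCO2)c(F)c1
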